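Squamatic acid is a depside: a single carbonyl carbon links C1 of ring A, which has the C2 hydroxyl and the C6 methyl as neighbours, to the phenolic oxygen at C4 of ring B. The route introduces that carbon as carbon monoxide. A palladium-catalysed aryloxycarbonylation joins a ring A C1 iodide, CO and the ring B C4 phenol, making the aryl–carbonyl C–C bond and the carbonyl–oxygen bond in one operation and avoiding a hindered acid chloride. The iodide is benzyl 2-(benzyloxy)-3-iodo-6-methoxy-4-methylbenzoate, made from symmetric 2,6-dihydroxy-4-methylbenzoic acid; the phenol is benzyl 2,4-dihydroxy-3,6-dimethylbenzoate. One hydrogenolysis then frees the target.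

Key step: step 7

Remark: the target has no stereocentre. Ring B is used with its C2 hydroxyl unprotected, on the assumption that this hydroxyl, chelated to the adjacent benzyl ester and flanked on both sides, does not compete with the C4 hydroxyl for the acyl group. On ring A, methylation precedes iodination so that the ether is placed on a symmetric diol.

Step 1
Reactants: 1 2,6-dihydroxy-4-methylbenzoic acid
Product: 2 benzyl 2,6-dihydroxy-4-methylbenzoate
Conditions: BnBr (1.05 equiv), KHCO3 (1.1 equiv), DMF, rt to 40 °C
Reagents that add atoms: benzyl bromide, BrCc1ccccc1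
Why: Carboxylate O-alkylation (SN2 esterification) should be selective because hydrogencarbonate deprotonates only the strongly acidic carboxyl group and leaves both chelated phenols protonated.

Step 2
Reactants: 2 benzyl 2,6-dihydroxy-4-methylbenzoate
Product: 3 benzyl 2-hydroxy-6-methoxy-4-methylbenzoate
Conditions: MeI (1.05 equiv), K2CO3 (1.1 equiv), acetone, rt
Reagents that add atoms: iodomethane, CI
Why: Williamson ether synthesis on a diol whose two hydroxyls are equivalent by symmetry can give only one mono-ether, and the remaining hydroxyl, now firmly hydrogen-bonded to the ester carbonyl, should resist a second methylation.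

Step 3
Reactants: 3 benzyl 2-hydroxy-6-methoxy-4-methylbenzoate
Product: 4 benzyl 2-hydroxy-3-iodo-6-methoxy-4-methylbenzoate
Conditions: NIS (1.05 equiv), TFA (cat.), MeCN, 0 °C to rt
Reagents that add atoms: N-iodosuccinimide, O=C1CCC(=O)N1I
Why: Electrophilic aromatic iodination should occur at benzoate C3, which is para to the methoxy group, ortho to the chelated hydroxyl and the less shielded open position (the methoxy methyl, turned away from the ester, lies over C5), as is usual for meta-alkoxyphenols and chelated ortho-hydroxyaryl carbonyl compounds.

Step 4
Reactants: 4 benzyl 2-hydroxy-3-iodo-6-methoxy-4-methylbenzoate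
Product: 5 benzyl 2-(benzyloxy)-3-iodo-6-methoxy-4-methylbenzoate
Conditions: BnBr (1.3 equiv), K2CO3 (2 equiv), DMF, 60 °C
Reagents that add atoms: benzyl bromide, BrCc1ccccc1
Why: Williamson benzylation of the only remaining hydroxyl masks the phenol next to iodine, so that no ortho-iodophenoxide can interfere with the carbonylation.

Step 5
Reactants: 6 methyl 2,4-dihydroxy-3,6-dimethylbenzoate
Product: 7 2,4-dihydroxy-3,6-dimethylbenzoic acid
Conditions: conc. H2SO4, 0 °C to rt; then ice–water
Reagents that add atoms: water, O
Why: Acid-mediated ester hydrolysis by the acylium (AAc1) pathway suits this doubly ortho-substituted benzoate, because the ortho and para hydroxyls stabilise the acylium ion that water captures on quenching, whereas hydroxide attack at the carbonyl is blocked.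

Step 6
Reactants: 7 2,4-dihydroxy-3,6-dimethylbenzoic acid
Product: 8 benzyl 2,4-dihydroxy-3,6-dimethylbenzoate
Conditions: BnBr (1.0 equiv), KHCO3 (1.1 equiv), DMF, rt
Reagents that add atoms: benzyl bromide, BrCc1ccccc1
Why: Carboxylate O-alkylation (SN2 esterification) under hydrogencarbonate should leave both phenols untouched, since only the carboxylic acid is deprotonated.

Step 7
Reactants: 5 benzyl 2-(benzyloxy)-3-iodo-6-methoxy-4-methylbenzoate; 9 carbon monoxide; 8 benzyl 2,4-dihydroxy-3,6-dimethylbenzoate (1.3 equiv)
Product: 10 tribenzyl squamatic acid, benzyl 2-(benzyloxy)-3-({4-[(benzyloxy)carbonyl]-3-hydroxy-2,5-dimethylphenoxy}carbonyl)-6-methoxy-4-methylbenzoate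
Conditions: Pd(OAc)2 (5 mol %), Xantphos (6 mol %), Et3N (3 equiv), CO (3 bar), toluene, 90 °C
Reagents that add atoms: carbon monoxide (compound 9), [C-]#[O+]
Why: Zerovalent palladium, generated in situ from Pd(OAc)2 and Xantphos, adds oxidatively to the C–I bond of 5, CO inserts into the aryl–palladium bond to give a divalent acylpalladium iodide, the triethylammonium phenoxide of 8 replaces iodide, and C–O reductive elimination releases the depside ester and returns zerovalent palladium. The closest known reaction type is the palladium-catalysed aryloxycarbonylation (carbonylative esterification) of aryl iodides with phenols, for which Xantphos is a standard ligand. No ring is closed and no stereocentre is formed. Three selectivities are needed: the site of carbonylation, fixed at ring A C1 by the iodine; CO insertion ahead of hydrodeiodination or direct aryl–oxygen coupling, favoured by CO pressure and by the wide-bite-angle diphosphine, with which direct aryl–O reductive elimination is slow; and acylation of the ring B C4 hydroxyl and not the C2 hydroxyl, secured because the C2 hydroxyl is hydrogen-bonded to the ester carbonyl, less acidic and flanked by two substituents. The benzyl esters and the benzyl ether are inert under these conditions, and the metal-bound acyl group should tolerate its two ortho substituents (benzyloxy and methyl) better than a free acid chloride would.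

Step 8
Reactants: 10 tribenzyl squamatic acid
Product: 11 squamatic acid
Conditions: H2 (1 atm), 10% Pd/C, EtOAc, rt
Reagents that add atoms: none
Why: Catalytic hydrogenolysis should cleave the two benzyl esters and the benzyl ether at their benzylic C–O bonds while leaving the aryl ester of the depside, which has no benzylic C–O bond, intact.

Compound list
1 | 2,6-dihydroxy-4-methylbenzoic acid | Cc1cc(O)c(C(=O)O)c(O)c1 | starting material
2 | benzyl 2,6-dihydroxy-4-methylbenzoate | Cc1cc(O)c(C(=O)OCc2ccccc2)c(O)c1 | intermediate
3 | benzyl 2-hydroxy-6-methoxy-4-methylbenzoate | COc1cc(C)cc(O)c1C(=O)OCc1ccccc1 | intermediate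
4 | benzyl 2-hydroxy-3-iodo-6-methoxy-4-methylbenzoate | COc1cc(C)c(I)c(O)c1C(=O)OCc1ccccc1 | intermediate
5 | benzyl 2-(benzyloxy)-3-iodo-6-methoxy-4-methylbenzoate | COc1cc(C)c(I)c(OCc2ccccc2)c1C(=O)OCc1ccccc1 | intermediate
6 | methyl 2,4-dihydroxy-3,6-dimethylbenzoate | COC(=O)c1c(C)cc(O)c(C)c1O | starting material
7 | 2,4-dihydroxy-3,6-dimethylbenzoic acid | Cc1cc(O)c(C)c(O)c1C(=O)O | intermediate
8 | benzyl 2,4-dihydroxy-3,6-dimethylbenzoate | Cc1cc(O)c(C)c(O)c1C(=O)OCc1ccccc1 | intermediate
9 | carbon monoxide | [C-]#[O+] | starting material
10 | tribenzyl squamatic acid, benzyl 2-(benzyloxy)-3-({4-[(benzyloxy)carbonyl]-3-hydroxy-2,5-dimethylphenoxy}carbonyl)-6-methoxy-4-methylbenzoate | COc1cc(C)c(C(=O)Oc2cc(C)c(C(=O)OCc3ccccc3)c(O)c2C)c(OCc2ccccc2)c1C(=O)OCc1ccccc1 | intermediate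
11 | squamatic acid, 3-[(4-carboxy-3-hydroxy-2,5-dimethylphenoxy)carbonyl]-2-hydroxy-6-methoxy-4-methylbenzoic acid | COc1cc(C)c(C(=O)Oc2cc(C)c(C(=O)O)c(O)c2C)c(O)c1C(=O)O | target

Total step count: 8. Longest linear sequence: 6 steps (steps 1, 2, 3, 4, 7, 8); the ring B branch (steps 5 and 6) joins at step 7.

Steps most likely to fail

Step 7. Carbon monoxide insertion or acyl transfer may stall at the palladium-bound aryl group, which carries two ortho substituents, so that hydrodeiodination takes over; some acyl group may also be delivered to the chelated C2 hydroxyl of ring B. The fallback sets out from 5 and introduces the carbonyl carbon as carbon dioxide, then forms the ester bond classically. Iodine–magnesium exchange with iPrMgCl·LiCl in THF at −30 °C should give [2-(benzyloxy)-3-(benzyloxycarbonyl)-4-methoxy-6-methylphenyl]magnesium chloride F1 (not isolated). Quenching with CO2 and acidic work-up should give 2-(benzyloxy)-3-[(benzyloxy)carbonyl]-4-methoxy-6-methylbenzoic acid F2. Trifluoroacetic anhydride in toluene at rt should convert F2 into its mixed trifluoroacetic anhydride F3 (not isolated), which acylates the C4 hydroxyl of 8 in the established depside manner. The route is rejoined at 10.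

Step 3. Iodination may partly go to the position para to the chelated hydroxyl, or a second iodine may enter, giving isomers that are hard to separate. The fallback sets out from 2 and reverses the order of iodination and methylation. NIS (1.0 equiv) in MeCN at 0 °C should give benzyl 2,6-dihydroxy-3-iodo-4-methylbenzoate F4, the only mono-iodide possible on the symmetric diol. NaH (2.2 equiv) in DMF at 0 °C should then form the disodium bis-phenoxide F5 (not isolated). One equivalent of MeI should alkylate F5 at the phenoxide remote from iodine, which is both the more basic and the less hindered of the two. The route is rejoined at 4.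

Step 5. The liberated electron-rich acid may lose carbon dioxide, or the ring may be sulfonated, in the strongly acidic medium. The fallback sets out from 6 and never generates the free acid. LiI in refluxing EtOAc should cleave the methyl ester by SN2 attack at the methyl carbon, giving lithium 2,4-dihydroxy-3,6-dimethylbenzoate F6 (not isolated). After a solvent switch to DMF, BnBr at rt should alkylate F6 at the carboxylate. The route is rejoined at 8.

Further compounds
F1 | step 7 | [2-(benzyloxy)-3-(benzyloxycarbonyl)-4-methoxy-6-methylphenyl]magnesium chloride | COc1cc(C)c([Mg]Cl)c(OCc2ccccc2)c1C(=O)OCc1ccccc1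
F2 | step 7 | 2-(benzyloxy)-3-[(benzyloxy)carbonyl]-4-methoxy-6-methylbenzoic acid | COc1cc(C)c(C(=O)O)c(OCc2ccccc2)c1C(=O)OCc1ccccc1
F3 | step 7 | mixed anhydride of F2 with trifluoroacetic acid | COc1cc(C)c(C(=O)OC(=O)C(F)(F)F)c(OCc2ccccc2)c1C(=O)OCc1ccccc1
F4 | step 3 | benzyl 2,6-dihydroxy-3-iodo-4-methylbenzoate | Cc1cc(O)c(C(=O)OCc2ccccc2)c(O)c1I
F5 | step 3 | disodium bis-phenoxide of F4 | Cc1cc([O-])c(C(=O)OCc2ccccc2)c([O-])c1I.[Na+].[Na+]
F6 | step 5 | lithium 2,4-dihydroxy-3,6-dimethylbenzoate | Cc1cc(O)c(C)c(O)c1C(=O)[O-].[Li+]
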